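Cuts: (i) the galloyl ester bond O3′–C(=O); (ii) the aryl ether bond O1–C8a of the pyran C ring; (iii) C2–C1′ (B-ring aryllithium plus Weinreb amide); (iv) C3–C4 (glycolate enolate plus A-ring benzyl bromide).
Enabling feature: O1 sits on A-ring carbon C8a, which is meta to O5 and O7 and ortho to C4a. C8a can therefore be carried as the bromide of 5-bromoresorcinol, and formylation para to one ether places the C4 carbon on C4a directly beside it.
Forward order: C3–C4, then C2–C1′, ketone reduction, closure of the C ring (the only ring built; the A, B and galloyl rings are bought), release of O3′, esterification, global hydrogenolysis.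
Stereochemistry: C3 (S) comes from an (R)-4-benzyloxazolidinone auxiliary in the alkylation. C2 (R) comes from 1,2-induction by C3 in a zinc-chelate reduction, which gives the anti alcohol. The ring closure breaks no bond at C2 or C3, so anti becomes 2,3-trans.

Key step: step 13

Remark (assumption): O3′ and O5′ are interchanged by rotation about C2–C1′, so a B ring with one free meta oxygen beside a 4′,5′-ketal defines the ester position unambiguously.
Remark: electrophilic halogenation of pyrogallol derivatives goes ortho/para to the outer oxygens, not to C5. The B ring is therefore taken from 5-bromo-1,2,3-trimethoxybenzene, in which the halogen is already para to the central oxygen.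
Remark: O3′ is masked as an allyl ether. An aryl silyl ether would be exposed to a caesium alkoxide at 110 °C in the ring closure.

Step 1
Reactants: 1 5-bromoresorcinol
Product: 2 1,3-bis(benzyloxy)-5-bromobenzene
Conditions: BnBr, K2CO3, DMF, 60 °C
Reagents that add atoms: benzyl bromide, BrCc1ccccc1
Why: Williamson ether synthesis on two acidic phenols is reliable, and benzyl is chosen because it falls in the final hydrogenolysis.

Step 2
Reactants: 2 1,3-bis(benzyloxy)-5-bromobenzene
Product: 4 2,4-bis(benzyloxy)-6-bromobenzaldehyde, via aryl iminium chloride 3 (not isolated)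
Conditions: POCl3, DMF, 0 → 90 °C; then H2O
Reagents that add atoms: N,N-dimethylformamide, CN(C)C=O (formyl carbon; NMe2 of 3); water, O (aldehyde oxygen); phosphoryl chloride, O=P(Cl)(Cl)Cl (chloride of 3 only)
Why: Vilsmeier–Haack formylation of 3,5-dialkoxybromobenzenes is known to go to the position para to one ether, ortho to the other and ortho to bromine rather than between the two ethers, which puts the future C4 carbon next to the future C8a–Br.

Step 3
Reactants: 4 2,4-bis(benzyloxy)-6-bromobenzaldehyde
Product: 5 [2,4-bis(benzyloxy)-6-bromophenyl]methanol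
Conditions: NaBH4, THF–MeOH, 0 °C
Reagents that add atoms: none
Why: Chemoselective borohydride reduction of an aryl aldehyde leaves the aryl bromide and the benzyl ethers untouched.

Step 4
Reactants: 5 [2,4-bis(benzyloxy)-6-bromophenyl]methanol
Product: 6 1,5-bis(benzyloxy)-3-bromo-2-(bromomethyl)benzene
Conditions: PBr3, Et2O, 0 °C
Reagents that add atoms: phosphorus tribromide, BrP(Br)Br
Why: The electron-rich benzylic alcohol is converted through its phosphite ester into the bromide by SN2 displacement at 0 °C, and the labile product should be used directly.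

Step 5
Reactants: 7 (R)-4-benzyl-1,3-oxazolidin-2-one; 8 benzyloxyacetyl chloride
Product: 10 (4R)-4-benzyl-3-[(benzyloxy)acetyl]-1,3-oxazolidin-2-one, via lithium oxazolidinide 9 (not isolated)
Conditions: n-BuLi, THF, −78 °C; then 8, −78 → 0 °C
Reagents that add atoms: n-butyllithium, [Li]CCCC (lithium of 9 only)
Why: N-acylation of the lithiated Evans oxazolidinone with an acid chloride is the standard entry to glycolate imides and does not touch the auxiliary stereocentre.

Step 6
Reactants: 10 (4R)-4-benzyl-3-[(benzyloxy)acetyl]-1,3-oxazolidin-2-one; 6 1,5-bis(benzyloxy)-3-bromo-2-(bromomethyl)benzene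
Product: 12 (4R)-4-benzyl-3-{(2S)-2-(benzyloxy)-3-[2,4-bis(benzyloxy)-6-bromophenyl]propanoyl}-1,3-oxazolidin-2-one, via sodium Z-enolate 11 (not isolated)
Conditions: NaHMDS, THF, −78 °C; then 6, −78 → −40 °C (imide in slight excess)
Reagents that add atoms: sodium hexamethyldisilazide, C[Si](C)(C)[N-][Si](C)(C)C.[Na+] (sodium of 11 only)
Why: Evans-type asymmetric alkylation of a glycolate imide, in which the sodium-chelated Z-enolate is shielded on one face by the C4 benzyl group of the (R)-auxiliary, so the reactive benzylic bromide should add to the opposite face and set the 2S centre (C3 of the flavan).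

Step 7
Reactants: 12 (4R)-4-benzyl-3-{(2S)-2-(benzyloxy)-3-[2,4-bis(benzyloxy)-6-bromophenyl]propanoyl}-1,3-oxazolidin-2-one
Product: 13 (2S)-2-(benzyloxy)-3-[2,4-bis(benzyloxy)-6-bromophenyl]-N-methoxy-N-methylpropanamide
Conditions: MeONHMe·HCl, AlMe3, CH2Cl2, −10 °C → rt; then 0.5 M HCl
Reagents that add atoms: N,O-dimethylhydroxylamine hydrochloride, CNOC.Cl
Why: Weinreb aminolysis with the aluminium amide attacks the more electrophilic exocyclic imide carbonyl, frees the auxiliary for reuse and, being non-basic, should leave the α-alkoxy centre intact.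

Step 8
Reactants: 14 5-bromo-1,2,3-trimethoxybenzene
Product: 15 5-bromobenzene-1,2,3-triol
Conditions: BBr3, CH2Cl2, −78 °C → rt; then H2O
Reagents that add atoms: none
Why: Exhaustive aryl methyl ether cleavage with BBr3 is standard and supplies the pyrogallol unit with bromine already para to the central oxygen, a pattern that direct bromination of pyrogallol does not give.

Step 9
Reactants: 15 5-bromobenzene-1,2,3-triol
Product: 16 6-bromo-2,2-diphenyl-1,3-benzodioxol-4-ol
Conditions: Ph2CCl2, Ph2O, 175 °C
Reagents that add atoms: dichlorodiphenylmethane, ClC(Cl)(c1ccccc1)c1ccccc1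
Why: Ketalisation of a catechol pair with dichlorodiphenylmethane can bridge only two neighbouring oxygens in a five-membered ring, so the symmetric triol should give one mono-phenol whose free OH is the future O3′.

Step 10
Reactants: 16 6-bromo-2,2-diphenyl-1,3-benzodioxol-4-ol
Product: 17 4-(allyloxy)-6-bromo-2,2-diphenyl-1,3-benzodioxole
Conditions: allyl bromide, K2CO3, DMF, rt
Reagents that add atoms: allyl bromide, C=CCBr
Why: Williamson allylation installs a base- and hydride-stable ether that palladium(0) removes later without touching benzyl ethers or the ketal.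

Step 11
Reactants: 17 4-(allyloxy)-6-bromo-2,2-diphenyl-1,3-benzodioxole; 13 (2S)-2-(benzyloxy)-3-[2,4-bis(benzyloxy)-6-bromophenyl]-N-methoxy-N-methylpropanamide
Product: 19 (2S)-1-[7-(allyloxy)-2,2-diphenyl-1,3-benzodioxol-5-yl]-2-(benzyloxy)-3-[2,4-bis(benzyloxy)-6-bromophenyl]propan-1-one, via aryllithium 18 (not isolated)
Conditions: n-BuLi (0.95 equiv per 17), THF, −78 °C; then 13, −78 → −40 °C
Reagents that add atoms: n-butyllithium, [Li]CCCC (lithium of 18 only)
Why: Weinreb ketone synthesis, in which bromine–lithium exchange is fast at −78 °C, the chelated tetrahedral adduct blocks over-addition and enolisation, and a slight deficit of n-BuLi together with the low temperature should keep the A-ring bromide out of halogen–metal exchange.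

Step 12
Reactants: 19 (2S)-1-[7-(allyloxy)-2,2-diphenyl-1,3-benzodioxol-5-yl]-2-(benzyloxy)-3-[2,4-bis(benzyloxy)-6-bromophenyl]propan-1-one
Product: 20 (1R,2S)-1-[7-(allyloxy)-2,2-diphenyl-1,3-benzodioxol-5-yl]-2-(benzyloxy)-3-[2,4-bis(benzyloxy)-6-bromophenyl]propan-1-ol (anti)
Conditions: Zn(BH4)2, Et2O–CH2Cl2, −78 → −20 °C
Reagents that add atoms: none
Why: Cram-chelate controlled reduction, in which zinc ties the ketone oxygen to the C2 benzyloxy oxygen in a five-membered chelate and hydride arrives from the face that carries H rather than the arylmethyl group, which should give the 1R carbinol, i.e. the anti (1R,2S) isomer.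

Step 13
Reactants: 20 (1R,2S)-1-[7-(allyloxy)-2,2-diphenyl-1,3-benzodioxol-5-yl]-2-(benzyloxy)-3-[2,4-bis(benzyloxy)-6-bromophenyl]propan-1-ol
Product: 21 (2R,3S)-2-[7-(allyloxy)-2,2-diphenyl-1,3-benzodioxol-5-yl]-3,5,7-tris(benzyloxy)chromane (2,3-trans flavan)
Conditions: CuI (10 mol %), 3,4,7,8-tetramethyl-1,10-phenanthroline (20 mol %), Cs2CO3, 4 Å MS, degassed toluene, 110 °C
Reagents that add atoms: none
Why: Cs2CO3 deprotonates the only free hydroxyl (C2–OH) and the alkoxide binds to the phenanthroline–Cu(I) centre, after which the tethered C8a–Br bond adds oxidatively and C–O reductive elimination from the seven-membered cupracycle (Cu, O1, C2, C3, C4, C4a, C8a) forms O1–C8a. The closest known reaction type is the ligand-assisted copper-catalysed Ullmann-type O-arylation of aliphatic alcohols, secondary benzylic ones included, with aryl bromides, whose intramolecular version gives chromans and dihydrobenzofurans. The pyran C ring closes in a 6-exo mode, since the breaking C–Br bond lies outside the six-membered ring O1–C2–C3–C4–C4a–C8a. No stereocentre is created, because only O–H and C(sp2)–Br bonds are broken, so C2 (R) and C3 (S) are carried over with retention and the anti alcohol maps onto the 2,3-trans flavan without passing through a benzylic cation or quinone methide. The step needs ring-size selectivity and O-arylation in preference to alcohol dehydrogenation or debromination: the benzyl ether on O3 removes the competing five-membered closure, copper alkoxides are far less prone to β-hydride loss than palladium alkoxides, and exclusion of air and water suppresses ketone and arene formation. The spectator groups (benzyl and allyl ethers, diphenyl ketal) are inert to carbonate base at 110 °C.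

Step 14
Reactants: 21 (2R,3S)-2-[7-(allyloxy)-2,2-diphenyl-1,3-benzodioxol-5-yl]-3,5,7-tris(benzyloxy)chromane
Product: 22 6-[(2R,3S)-3,5,7-tris(benzyloxy)chroman-2-yl]-2,2-diphenyl-1,3-benzodioxol-4-ol
Conditions: Pd(PPh3)4 (5 mol %), morpholine, THF, rt
Reagents that add atoms: none
Why: Tsuji–Trost-type deallylation, in which Pd(0) ionises only the allyl aryl ether to a π-allyl complex that morpholine traps, so benzyl ethers, ketal and both stereocentres are untouched.

Step 15
Reactants: 22 6-[(2R,3S)-3,5,7-tris(benzyloxy)chroman-2-yl]-2,2-diphenyl-1,3-benzodioxol-4-ol; 23 3,4,5-tris(benzyloxy)benzoic acid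
Product: 24 6-[(2R,3S)-3,5,7-tris(benzyloxy)chroman-2-yl]-2,2-diphenyl-1,3-benzodioxol-4-yl 3,4,5-tris(benzyloxy)benzoate
Conditions: DCC, DMAP, CH2Cl2, 0 °C → rt
Reagents that add atoms: none
Why: Steglich esterification of the single free phenol with the protected gallic acid fixes the ester at O3′ because every other oxygen is blocked.

Step 16
Reactants: 24 6-[(2R,3S)-3,5,7-tris(benzyloxy)chroman-2-yl]-2,2-diphenyl-1,3-benzodioxol-4-yl 3,4,5-tris(benzyloxy)benzoate
Product: 25 (2R,3S)-gallocatechin 3′-O-gallate
Conditions: H2 (1 atm), Pd(OH)2/C, THF–MeOH, rt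
Reagents that add atoms: none
Why: Catalytic hydrogenolysis under neutral conditions cleaves the six benzyl ethers and the diphenylmethylene ketal in one operation, as is usual for protected catechin gallates, while the aryl ester and the C2–O1 bond should survive and the neutral medium avoids acyl migration and C2 epimerisation.

Compound list
1 | 5-bromoresorcinol | Oc1cc(O)cc(Br)c1 | starting material
2 | 1,3-bis(benzyloxy)-5-bromobenzene | Brc1cc(OCc2ccccc2)cc(OCc2ccccc2)c1 | intermediate
3 | N-[2,4-bis(benzyloxy)-6-bromobenzylidene]-N-methylmethanaminium chloride | C[N+](C)=Cc1c(Br)cc(OCc2ccccc2)cc1OCc1ccccc1.[Cl-] | intermediate (not isolated)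
4 | 2,4-bis(benzyloxy)-6-bromobenzaldehyde | O=Cc1c(Br)cc(OCc2ccccc2)cc1OCc1ccccc1 | intermediate
5 | [2,4-bis(benzyloxy)-6-bromophenyl]methanol | OCc1c(Br)cc(OCc2ccccc2)cc1OCc1ccccc1 | intermediate
6 | 1,5-bis(benzyloxy)-3-bromo-2-(bromomethyl)benzene | BrCc1c(Br)cc(OCc2ccccc2)cc1OCc1ccccc1 | intermediate
7 | (R)-4-benzyl-1,3-oxazolidin-2-one | O=C1N[C@H](Cc2ccccc2)CO1 | starting material
8 | benzyloxyacetyl chloride | O=C(Cl)COCc1ccccc1 | starting material
9 | lithium (R)-4-benzyl-2-oxo-1,3-oxazolidin-3-ide | [Li+].O=C1[N-][C@H](Cc2ccccc2)CO1 | intermediate (not isolated)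
10 | (4R)-4-benzyl-3-[(benzyloxy)acetyl]-1,3-oxazolidin-2-one | O=C1OC[C@@H](Cc2ccccc2)N1C(=O)COCc1ccccc1 | intermediate
11 | sodium (Z)-enolate of 10 | [Na+].[O-]/C(=C\OCc1ccccc1)N1C(=O)OC[C@H]1Cc1ccccc1 | intermediate (not isolated)
12 | (4R)-4-benzyl-3-{(2S)-2-(benzyloxy)-3-[2,4-bis(benzyloxy)-6-bromophenyl]propanoyl}-1,3-oxazolidin-2-one | O=C1OC[C@@H](Cc2ccccc2)N1C(=O)[C@@H](OCc1ccccc1)Cc1c(Br)cc(OCc2ccccc2)cc1OCc1ccccc1 | intermediate
13 | (2S)-2-(benzyloxy)-3-[2,4-bis(benzyloxy)-6-bromophenyl]-N-methoxy-N-methylpropanamide | CON(C)C(=O)[C@@H](OCc1ccccc1)Cc1c(Br)cc(OCc2ccccc2)cc1OCc1ccccc1 | intermediate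
14 | 5-bromo-1,2,3-trimethoxybenzene | COc1cc(Br)cc(OC)c1OC | starting material
15 | 5-bromobenzene-1,2,3-triol | Oc1cc(Br)cc(O)c1O | intermediate
16 | 6-bromo-2,2-diphenyl-1,3-benzodioxol-4-ol | Oc1cc(Br)cc2OC(c3ccccc3)(c3ccccc3)Oc12 | intermediate
17 | 4-(allyloxy)-6-bromo-2,2-diphenyl-1,3-benzodioxole | C=CCOc1cc(Br)cc2OC(c3ccccc3)(c3ccccc3)Oc12 | intermediate
18 | [7-(allyloxy)-2,2-diphenyl-1,3-benzodioxol-5-yl]lithium | [Li]c1cc(OCC=C)c2OC(c3ccccc3)(c3ccccc3)Oc2c1 | intermediate (not isolated)
19 | (2S)-1-[7-(allyloxy)-2,2-diphenyl-1,3-benzodioxol-5-yl]-2-(benzyloxy)-3-[2,4-bis(benzyloxy)-6-bromophenyl]propan-1-one | C=CCOc1cc(C(=O)[C@@H](OCc2ccccc2)Cc2c(Br)cc(OCc3ccccc3)cc2OCc2ccccc2)cc2OC(c3ccccc3)(c3ccccc3)Oc12 | intermediate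
20 | (1R,2S)-1-[7-(allyloxy)-2,2-diphenyl-1,3-benzodioxol-5-yl]-2-(benzyloxy)-3-[2,4-bis(benzyloxy)-6-bromophenyl]propan-1-ol | C=CCOc1cc([C@@H](O)[C@@H](OCc2ccccc2)Cc2c(Br)cc(OCc3ccccc3)cc2OCc2ccccc2)cc2OC(c3ccccc3)(c3ccccc3)Oc12 | intermediate
21 | (2R,3S)-2-[7-(allyloxy)-2,2-diphenyl-1,3-benzodioxol-5-yl]-3,5,7-tris(benzyloxy)chromane | C=CCOc1cc([C@H]2Oc3cc(OCc4ccccc4)cc(OCc4ccccc4)c3C[C@@H]2OCc2ccccc2)cc2OC(c3ccccc3)(c3ccccc3)Oc12 | intermediate
22 | 6-[(2R,3S)-3,5,7-tris(benzyloxy)chroman-2-yl]-2,2-diphenyl-1,3-benzodioxol-4-ol | Oc1cc([C@H]2Oc3cc(OCc4ccccc4)cc(OCc4ccccc4)c3C[C@@H]2OCc2ccccc2)cc2OC(c3ccccc3)(c3ccccc3)Oc12 | intermediate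
23 | 3,4,5-tris(benzyloxy)benzoic acid | OC(=O)c1cc(OCc2ccccc2)c(OCc2ccccc2)c(OCc2ccccc2)c1 | starting material
24 | 6-[(2R,3S)-3,5,7-tris(benzyloxy)chroman-2-yl]-2,2-diphenyl-1,3-benzodioxol-4-yl 3,4,5-tris(benzyloxy)benzoate | O=C(Oc1cc([C@H]2Oc3cc(OCc4ccccc4)cc(OCc4ccccc4)c3C[C@@H]2OCc2ccccc2)cc2OC(c3ccccc3)(c3ccccc3)Oc12)c1cc(OCc2ccccc2)c(OCc2ccccc2)c(OCc2ccccc2)c1 | intermediate
25 | (2R,3S)-gallocatechin 3′-O-gallate | O=C(Oc1cc([C@H]2Oc3cc(O)cc(O)c3C[C@@H]2O)cc(O)c1O)c1cc(O)c(O)c(O)c1 | target

Total step count: 16. Longest linear sequence: 12 (steps 1–4, 6, 7, 11–16).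

Steps most likely to fail

First risk, step 13 (C-ring closure). Oxidative addition at the ortho-substituted bromide may be slow. Protodebromination or dehydrogenation of the copper alkoxide could then overtake C–O bond formation. The fallback builds the same ring from its other end, O1–C2, by SN2 displacement.
- It sets out from ketone 19. Catalyst-controlled transfer hydrogenation with RuCl[(R,R)-TsDPEN](p-cymene) in HCO2H–Et3N should give the (1S,2S)-syn bromo alcohol F1.
- Treatment with n-BuLi (2.2 equiv, THF, −78 °C; alkoxide formation, then Br–Li exchange), then B(OMe)3 and aqueous work-up, should give the arylboronic acid F2.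
- Oxidation with H2O2–NaOH converts this into the phenol F3.
- A Mitsunobu cyclisation (PPh3, DIAD, THF, 0 °C) then displaces the activated benzylic oxygen with inversion, and the fallback comes back to the route at flavan 21.

Second risk, step 11 (ketone synthesis). Three processes could erode the coupling: halogen–metal exchange between the aryllithium and the A-ring bromide, deprotonation α to the amide with loss of configurational purity, and sluggish addition to the crowded amide. The fallback changes the oxidation level of the electrophile.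
- It sets out from amide 13. DIBAL-H (toluene, −78 °C) should give the (S)-α-benzyloxy aldehyde F4.
- This aldehyde captures aryllithium 18 at −78 °C much faster than any exchange can occur and gives the C1-epimeric carbinols F5.
- Dess–Martin oxidation of the mixture converges on ketone 19, where the fallback rejoins the route.

Third risk, step 12 (reduction). Incomplete zinc chelation would lower the facial selectivity, and liberated borane could hydroborate the allyl ether. The fallback replaces substrate control by boron-free catalyst control. Noyori-type asymmetric transfer hydrogenation of 19 with RuCl[(S,S)-TsDPEN](p-cymene) in HCO2H–Et3N should deliver the 1R carbinol by the usual aryl/alkyl sense of induction. It sets out from 19, returns at 20 and makes no new compound (F0).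

Further compounds
F1 | step 13 | (1S,2S)-1-[7-(allyloxy)-2,2-diphenyl-1,3-benzodioxol-5-yl]-2-(benzyloxy)-3-[2,4-bis(benzyloxy)-6-bromophenyl]propan-1-ol (syn) | C=CCOc1cc([C@H](O)[C@@H](OCc2ccccc2)Cc2c(Br)cc(OCc3ccccc3)cc2OCc2ccccc2)cc2OC(c3ccccc3)(c3ccccc3)Oc12
F2 | step 13 | (2-{(2S,3S)-3-[7-(allyloxy)-2,2-diphenyl-1,3-benzodioxol-5-yl]-2-(benzyloxy)-3-hydroxypropyl}-3,5-bis(benzyloxy)phenyl)boronic acid | C=CCOc1cc([C@H](O)[C@@H](OCc2ccccc2)Cc2c(B(O)O)cc(OCc3ccccc3)cc2OCc2ccccc2)cc2OC(c3ccccc3)(c3ccccc3)Oc12
F3 | step 13 | 2-{(2S,3S)-3-[7-(allyloxy)-2,2-diphenyl-1,3-benzodioxol-5-yl]-2-(benzyloxy)-3-hydroxypropyl}-3,5-bis(benzyloxy)phenol | C=CCOc1cc([C@H](O)[C@@H](OCc2ccccc2)Cc2c(O)cc(OCc3ccccc3)cc2OCc2ccccc2)cc2OC(c3ccccc3)(c3ccccc3)Oc12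
F4 | step 11 | (2S)-2-(benzyloxy)-3-[2,4-bis(benzyloxy)-6-bromophenyl]propanal | O=C[C@@H](OCc1ccccc1)Cc1c(Br)cc(OCc2ccccc2)cc1OCc1ccccc1
F5 | step 11 | (2S)-1-[7-(allyloxy)-2,2-diphenyl-1,3-benzodioxol-5-yl]-2-(benzyloxy)-3-[2,4-bis(benzyloxy)-6-bromophenyl]propan-1-ol, mixture of C1 epimers | C=CCOc1cc(C(O)[C@@H](OCc2ccccc2)Cc2c(Br)cc(OCc3ccccc3)cc2OCc2ccccc2)cc2OC(c3ccccc3)(c3ccccc3)Oc12
F0 | step 12 | none | none
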